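**Strategy.** The furan ring is disconnected at the C2–C3 bond. In the benzofuran, C2 carries O1 and ring B, so in an open precursor it is the methylene of an aryl benzyl ether, whose C–H bonds are activated by both neighbours and lie five atoms from C3. A dirhodium carbene generated at C3 from an aryldiazoacetate on ring A inserts into that C–H bond, forging C2–C3, closing the five-membered ring and installing the ester that later becomes the formyl group. The precursor is a ring-A aryldiazoacetate whose ortho oxygen bears the protected ring-B benzyl group; the side-chain alcohol is silylated and the catechol is masked as acid-labile acetals.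

Key step: step 8

Remarks on the chemistry:
- The diazo ester is taken as ethyl, because ethyl diazoacetate is the commercial and less hazardous reagent and the ester alkyl group is lost in the reduction.
- The ring-B catechol is carried as its bis(methoxymethyl) ether, not as benzyl ethers: no hydrogenolysis is then needed beside the aryl aldehyde and the benzofuran, and all three protecting groups fall in one acid step.
- The target has no stereocentre; the two centres set in the key step are erased by the dehydrogenation, so the dihydrobenzofuran is made racemic and its cis/trans ratio is immaterial.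

**Route**

Step 1
Reactants: 1 3,4-dihydroxy-5-methoxybenzaldehyde
Product: 2 3-methoxy-4,5-bis(methoxymethoxy)benzaldehyde
Conditions: MOMCl, i-Pr2NEt, CH2Cl2, 0 °C to rt
Reagents that add atoms: chloromethyl methyl ether (MOMCl), COCCl
Why: Both phenolic hydroxyls should be O-alkylated by the reactive α-chloro ether under amine base (acetal protection of a catechol), with no competing reaction at the aldehyde.

Step 2
Reactants: 2 3-methoxy-4,5-bis(methoxymethoxy)benzaldehyde
Product: 3 [3-methoxy-4,5-bis(methoxymethoxy)phenyl]methanol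
Conditions: NaBH4, MeOH, 0 °C
Reagents that add atoms: none
Why: Borohydride reduction of an aryl aldehyde to the benzylic alcohol is reliable and leaves the acetals untouched.

Step 3
Reactants: 3 [3-methoxy-4,5-bis(methoxymethoxy)phenyl]methanol
Product: 4 5-(bromomethyl)-1-methoxy-2,3-bis(methoxymethoxy)benzene
Conditions: CBr4, PPh3, CH2Cl2, 0 °C; short silica pad, used at once
Reagents that add atoms: carbon tetrabromide, BrC(Br)(Br)Br
Why: The Appel reaction converts the primary benzylic alcohol into the bromide through an alkoxyphosphonium ion under neutral conditions, so the acid-labile acetals should survive.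

Step 4
Reactants: 5 dihydroconiferyl alcohol
Product: 6 4-(3-hydroxypropyl)-2-iodo-6-methoxyphenol
Conditions: I2, KI, NaHCO3, H2O/THF, 0 °C to rt; Na2S2O3 quench
Reagents that add atoms: iodine, II
Why: Electrophilic aromatic iodination proceeds through the phenoxide, whose para position is blocked by the side chain, so iodine should enter the only free position ortho to the hydroxyl.

Step 5
Reactants: 6 4-(3-hydroxypropyl)-2-iodo-6-methoxyphenol; 4 5-(bromomethyl)-1-methoxy-2,3-bis(methoxymethoxy)benzene
Product: 7 3-(3-iodo-5-methoxy-4-{[3-methoxy-4,5-bis(methoxymethoxy)phenyl]methoxy}phenyl)propan-1-ol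
Conditions: K2CO3, DMF, rt
Reagents that add atoms: none
Why: In this Williamson ether synthesis K2CO3 deprotonates only the phenol, and the phenoxide displaces the benzylic bromide by SN2 while the aliphatic alcohol stays free.

Step 6
Reactants: 7 3-(3-iodo-5-methoxy-4-{[3-methoxy-4,5-bis(methoxymethoxy)phenyl]methoxy}phenyl)propan-1-ol
Product: 8 tert-butyl[3-(3-iodo-5-methoxy-4-{[3-methoxy-4,5-bis(methoxymethoxy)phenyl]methoxy}phenyl)propoxy]dimethylsilane
Conditions: TBSCl, imidazole, CH2Cl2, rt
Reagents that add atoms: tert-butyldimethylsilyl chloride (TBSCl), CC(C)(C)[Si](C)(C)Cl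
Why: Imidazole-promoted silylation of the only remaining hydroxyl removes the O–H bond that would otherwise trap the carbene in step 8.

Step 7
Reactants: 8 tert-butyl[3-(3-iodo-5-methoxy-4-{[3-methoxy-4,5-bis(methoxymethoxy)phenyl]methoxy}phenyl)propoxy]dimethylsilane; 9 ethyl diazoacetate
Product: 10 ethyl 2-diazo-2-[5-{3-[(tert-butyldimethylsilyl)oxy]propyl}-3-methoxy-2-{[3-methoxy-4,5-bis(methoxymethoxy)phenyl]methoxy}phenyl]acetate
Conditions: Pd(PPh3)4 (5 mol%), Ag2CO3 (0.5 equiv), Et3N, toluene, rt, dark
Reagents that add atoms: none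
Why: In this palladium-catalysed cross-coupling of an aryl iodide with a diazoacetate, zerovalent palladium inserts into the C–I bond, Ag2CO3 removes iodide, the deprotonated diazo ester binds through carbon, and reductive elimination at room temperature forms the aryl–carbon bond with the diazo group retained.

Step 8
Reactants: 10 ethyl 2-diazo-2-[5-{3-[(tert-butyldimethylsilyl)oxy]propyl}-3-methoxy-2-{[3-methoxy-4,5-bis(methoxymethoxy)phenyl]methoxy}phenyl]acetate
Product: 11 ethyl rac-(2R,3S)-5-{3-[(tert-butyldimethylsilyl)oxy]propyl}-7-methoxy-2-[3-methoxy-4,5-bis(methoxymethoxy)phenyl]-2,3-dihydro-1-benzofuran-3-carboxylate (cis)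
Conditions: Rh2(OAc)4 (1 mol%), CH2Cl2, rt, slow addition of 10 under argon
Reagents that add atoms: none
Why: Rh2(OAc)4 expels dinitrogen from the diazo carbon to give an electrophilic donor–acceptor carbene at the future C3, stabilised by ring A and the ester, which inserts into one C–H bond of the ArO–CH2–aryl group through a concerted, asynchronous three-centre transition state with hydride-transfer character, creating the C2–C3 bond. The closest known reaction type is the dirhodium-catalysed intramolecular C–H insertion of ortho-benzyloxy aryldiazoacetates, which gives 2-aryl-2,3-dihydrobenzofuran-3-carboxylates. The dihydrofuran ring is closed as a five-membered ring by 1,5 insertion, the mode preferred by rhodium carbenes, with O1, C7a and C3a of the tether already fixed on ring A. C2 and C3 are formed together in that one transition state; with an achiral catalyst the product is racemic, and the cis relation is expected under kinetic control because the ring-B aryl group turns away from the carboxylate wall of the catalyst, while any trans isomer converges in step 9. The step needs chemoselectivity for this C–H bond over ylide formation, addition to ring B and carbene dimerisation: the charge building up at C2 is stabilised by O1 and the electron-rich ring B, attack on the ether oxygen would require a four-membered ylide, the methoxy, acetal and silyloxy C–H bonds cannot reach the carbene, and slow addition keeps the diazo concentration low.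

Step 9
Reactants: 11 ethyl rac-(2R,3S)-5-{3-[(tert-butyldimethylsilyl)oxy]propyl}-7-methoxy-2-[3-methoxy-4,5-bis(methoxymethoxy)phenyl]-2,3-dihydro-1-benzofuran-3-carboxylate (cis)
Product: 12 ethyl 5-{3-[(tert-butyldimethylsilyl)oxy]propyl}-7-methoxy-2-[3-methoxy-4,5-bis(methoxymethoxy)phenyl]-1-benzofuran-3-carboxylate
Conditions: DDQ (1.5 equiv), anhydrous 1,4-dioxane, 90 °C
Reagents that add atoms: none
Why: In this quinone dehydrogenation DDQ abstracts hydride from C2, which is benzylic to ring B and bonded to O1, and the resulting oxocarbenium ion loses the acidic C3 proton to give the aromatic benzofuran, removing both stereocentres.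

Step 10
Reactants: 12 ethyl 5-{3-[(tert-butyldimethylsilyl)oxy]propyl}-7-methoxy-2-[3-methoxy-4,5-bis(methoxymethoxy)phenyl]-1-benzofuran-3-carboxylate
Product: 13 (5-{3-[(tert-butyldimethylsilyl)oxy]propyl}-7-methoxy-2-[3-methoxy-4,5-bis(methoxymethoxy)phenyl]-1-benzofuran-3-yl)methanol
Conditions: i-Bu2AlH (3 equiv), CH2Cl2, −78 to 0 °C; aqueous KNaC4H4O6 work-up
Reagents that add atoms: none
Why: Hydride reduction with i-Bu2AlH takes the conjugated ester to the primary alcohol and should leave the silyl ether, the acetals and the benzofuran intact at low temperature.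

Step 11
Reactants: 13 (5-{3-[(tert-butyldimethylsilyl)oxy]propyl}-7-methoxy-2-[3-methoxy-4,5-bis(methoxymethoxy)phenyl]-1-benzofuran-3-yl)methanol
Product: 14 5-{3-[(tert-butyldimethylsilyl)oxy]propyl}-7-methoxy-2-[3-methoxy-4,5-bis(methoxymethoxy)phenyl]-1-benzofuran-3-carbaldehyde
Conditions: activated MnO2 (excess), CH2Cl2, rt
Reagents that add atoms: none
Why: MnO2 oxidises benzylic-type heteroaryl carbinols selectively and should stop cleanly at the aldehyde.

Step 12
Reactants: 14 5-{3-[(tert-butyldimethylsilyl)oxy]propyl}-7-methoxy-2-[3-methoxy-4,5-bis(methoxymethoxy)phenyl]-1-benzofuran-3-carbaldehyde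
Product: 15 Mururin C, 2-(3,4-dihydroxy-5-methoxyphenyl)-5-(3-hydroxypropyl)-7-methoxy-1-benzofuran-3-carbaldehyde
Conditions: 3 M aqueous HCl, THF, 45 °C, degassed, under argon
Reagents that add atoms: none
Why: Acid hydrolysis cleaves both methoxymethyl acetals and the primary silyl ether in one operation, while the aldehyde, the benzofuran and the aryl methyl ethers are stable to dilute acid and the air-sensitive catechol is never exposed to base.

**Compound list**

1 | 3,4-dihydroxy-5-methoxybenzaldehyde | COc1cc(C=O)cc(O)c1O | starting material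
2 | 3-methoxy-4,5-bis(methoxymethoxy)benzaldehyde | COc1cc(C=O)cc(OCOC)c1OCOC | intermediate
3 | [3-methoxy-4,5-bis(methoxymethoxy)phenyl]methanol | COc1cc(CO)cc(OCOC)c1OCOC | intermediate
4 | 5-(bromomethyl)-1-methoxy-2,3-bis(methoxymethoxy)benzene | COc1cc(CBr)cc(OCOC)c1OCOC | intermediate
5 | dihydroconiferyl alcohol, 4-(3-hydroxypropyl)-2-methoxyphenol | COc1cc(CCCO)ccc1O | starting material
6 | 4-(3-hydroxypropyl)-2-iodo-6-methoxyphenol | COc1cc(CCCO)cc(I)c1O | intermediate
7 | 3-(3-iodo-5-methoxy-4-{[3-methoxy-4,5-bis(methoxymethoxy)phenyl]methoxy}phenyl)propan-1-ol | COc1cc(CCCO)cc(I)c1OCc1cc(OC)c(OCOC)c(OCOC)c1 | intermediate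
8 | tert-butyl[3-(3-iodo-5-methoxy-4-{[3-methoxy-4,5-bis(methoxymethoxy)phenyl]methoxy}phenyl)propoxy]dimethylsilane | COc1cc(CCCO[Si](C)(C)C(C)(C)C)cc(I)c1OCc1cc(OC)c(OCOC)c(OCOC)c1 | intermediate
9 | ethyl diazoacetate | CCOC(=O)C=[N+]=[N-] | starting material
10 | ethyl 2-diazo-2-[5-{3-[(tert-butyldimethylsilyl)oxy]propyl}-3-methoxy-2-{[3-methoxy-4,5-bis(methoxymethoxy)phenyl]methoxy}phenyl]acetate | CCOC(=O)C(=[N+]=[N-])c1cc(CCCO[Si](C)(C)C(C)(C)C)cc(OC)c1OCc1cc(OC)c(OCOC)c(OCOC)c1 | intermediate
11 | ethyl rac-(2R,3S)-5-{3-[(tert-butyldimethylsilyl)oxy]propyl}-7-methoxy-2-[3-methoxy-4,5-bis(methoxymethoxy)phenyl]-2,3-dihydro-1-benzofuran-3-carboxylate (cis, racemic, one enantiomer drawn) | CCOC(=O)[C@@H]1[C@H](c2cc(OC)c(OCOC)c(OCOC)c2)Oc2c(OC)cc(CCCO[Si](C)(C)C(C)(C)C)cc21 | intermediate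
12 | ethyl 5-{3-[(tert-butyldimethylsilyl)oxy]propyl}-7-methoxy-2-[3-methoxy-4,5-bis(methoxymethoxy)phenyl]-1-benzofuran-3-carboxylate | CCOC(=O)c1c(-c2cc(OC)c(OCOC)c(OCOC)c2)oc2c(OC)cc(CCCO[Si](C)(C)C(C)(C)C)cc12 | intermediate
13 | (5-{3-[(tert-butyldimethylsilyl)oxy]propyl}-7-methoxy-2-[3-methoxy-4,5-bis(methoxymethoxy)phenyl]-1-benzofuran-3-yl)methanol | OCc1c(-c2cc(OC)c(OCOC)c(OCOC)c2)oc2c(OC)cc(CCCO[Si](C)(C)C(C)(C)C)cc12 | intermediate
14 | 5-{3-[(tert-butyldimethylsilyl)oxy]propyl}-7-methoxy-2-[3-methoxy-4,5-bis(methoxymethoxy)phenyl]-1-benzofuran-3-carbaldehyde | O=Cc1c(-c2cc(OC)c(OCOC)c(OCOC)c2)oc2c(OC)cc(CCCO[Si](C)(C)C(C)(C)C)cc12 | intermediate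
15 | Mururin C, 2-(3,4-dihydroxy-5-methoxyphenyl)-5-(3-hydroxypropyl)-7-methoxy-1-benzofuran-3-carbaldehyde | COc1cc(-c2oc3c(OC)cc(CCCO)cc3c2C=O)cc(O)c1O | target

**Count and risk**

Total step count: 12. Longest linear sequence: 11 steps (steps 1, 2, 3, 5, 6, 7, 8, 9, 10, 11, 12 from compound 1).

Steps most likely to fail:

1. Step 7. Oxidative addition into the hindered, electron-rich aryl iodide may be slower than palladium-induced loss of dinitrogen from the diazo ester, so the diazo partner could be consumed before coupling. The fallback sets out from compound 8 and separates C–C bond formation from diazo installation. Negishi-type α-arylation of 8 with BrZnCH2CO2Et (Pd(dba)2, XPhos, THF, rt to 60 °C) should give the ethyl arylacetate F1. Regitz diazo transfer to F1 with 4-acetamidobenzenesulfonyl azide and DBU in MeCN then comes back to the route at compound 10.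

2. Step 8. The carbene may be diverted into dimerisation or azine formation, or into addition to the electron-rich ring B, instead of inserting. The fallback builds the benzofuran by alkyne chemistry; it sets out from compounds 2 and 6 and comes back at compound 14. Homologation of 2 with dimethyl (1-diazo-2-oxopropyl)phosphonate and K2CO3 in MeOH should give the aryl alkyne F2. Sonogashira coupling of F2 with iodophenol 6 (PdCl2(PPh3)2, CuI, Et3N, DMF, 60 °C) with in-flask 5-endo closure of the phenol onto the alkyne should give the 2-arylbenzofuran propanol F3. Silylation with TBSCl and imidazole gives the silyl ether F4, and NBS in CH2Cl2 at 0 °C brominates the nucleophilic C3 to give the 3-bromobenzofuran F5. Bromine–lithium exchange with n-BuLi in THF at −78 °C and a DMF quench then delivers compound 14.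

3. Step 9. Hydride abstraction may also occur at the side-chain methylene para to O1, or the acidic hydroquinone formed at high temperature may strip acetal or silyl groups, leading to over-oxidation or loss of protection. The fallback sets out from compound 11, comes back at compound 12, and replaces hydride abstraction by enolate selenation and syn elimination. Deprotonation at C3 with LiN(SiMe3)2 in THF at −78 °C is expected to be safe, because ring opening of the enolate is a stereoelectronically disfavoured reverse 5-endo process. Trapping with PhSeBr anti to the ring-B aryl group should give the C3 selenide F6. Oxidation with H2O2 in CH2Cl2 at 0 °C gives the selenoxide F7, which should lose the selenium group together with the cis C2 hydrogen to form compound 12.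

Further compounds
F1 | step 7 | ethyl 2-[5-{3-[(tert-butyldimethylsilyl)oxy]propyl}-3-methoxy-2-{[3-methoxy-4,5-bis(methoxymethoxy)phenyl]methoxy}phenyl]acetate | CCOC(=O)Cc1cc(CCCO[Si](C)(C)C(C)(C)C)cc(OC)c1OCc1cc(OC)c(OCOC)c(OCOC)c1
F2 | step 8 | 5-ethynyl-1-methoxy-2,3-bis(methoxymethoxy)benzene | C#Cc1cc(OC)c(OCOC)c(OCOC)c1
F3 | step 8 | 3-{7-methoxy-2-[3-methoxy-4,5-bis(methoxymethoxy)phenyl]-1-benzofuran-5-yl}propan-1-ol | OCCCc1cc(OC)c2oc(-c3cc(OC)c(OCOC)c(OCOC)c3)cc2c1
F4 | step 8 | tert-butyl(3-{7-methoxy-2-[3-methoxy-4,5-bis(methoxymethoxy)phenyl]-1-benzofuran-5-yl}propoxy)dimethylsilane | CC(C)(C)[Si](C)(C)OCCCc1cc(OC)c2oc(-c3cc(OC)c(OCOC)c(OCOC)c3)cc2c1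
F5 | step 8 | (3-{3-bromo-7-methoxy-2-[3-methoxy-4,5-bis(methoxymethoxy)phenyl]-1-benzofuran-5-yl}propoxy)(tert-butyl)dimethylsilane | CC(C)(C)[Si](C)(C)OCCCc1cc(OC)c2oc(-c3cc(OC)c(OCOC)c(OCOC)c3)c(Br)c2c1
F6 | step 9 | ethyl 5-{3-[(tert-butyldimethylsilyl)oxy]propyl}-7-methoxy-2-[3-methoxy-4,5-bis(methoxymethoxy)phenyl]-3-(phenylselanyl)-2,3-dihydro-1-benzofuran-3-carboxylate (racemic, selenium trans to the ring-B aryl group, one enantiomer drawn) | CCOC(=O)[C@]1([Se]c2ccccc2)[C@H](c2cc(OC)c(OCOC)c(OCOC)c2)Oc2c(OC)cc(CCCO[Si](C)(C)C(C)(C)C)cc21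
F7 | step 9 | ethyl 5-{3-[(tert-butyldimethylsilyl)oxy]propyl}-7-methoxy-2-[3-methoxy-4,5-bis(methoxymethoxy)phenyl]-3-(phenylseleninyl)-2,3-dihydro-1-benzofuran-3-carboxylate (racemic, configuration at selenium undefined) | CCOC(=O)[C@]1([Se](=O)c2ccccc2)[C@H](c2cc(OC)c(OCOC)c(OCOC)c2)Oc2c(OC)cc(CCCO[Si](C)(C)C(C)(C)C)cc21
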